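Ring D, the quinone, is built late from an alkyne. Its aryloxy carbon and the neighbouring carbon bearing the CH2CH2 arm are the two carbons of an aryl ynol ether (ring C–O–C≡C–CH2CH2–ring A); the other four ring carbons come from cyclobutenone. A Danheiser benzannulation joins the aryloxy carbon to the ketene α-carbon, which becomes the C=O flanked by CH=CH, and closes ring D as a 2-alkyl-3-aryloxyphenol in one operation. Para-oxidation gives the quinone, ring-closing metathesis of two styrene ends closes the 18-membered ring, and one hydrogenation saturates the bridge and frees the ring B phenol.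

Key step: step 7

Remark: macrocyclic stilbene 18 is expected as an E/Z mixture; both isomers converge in step 10, so its double-bond geometry is left open in the SMILES.

Step 1
Reactants: 1 [4-(3-methoxy-3-oxopropyl)phenyl]boronic acid; 2 4-(benzyloxy)-3-hydroxybenzaldehyde
Product: 3 methyl 3-{4-[2-(benzyloxy)-5-formylphenoxy]phenyl}propanoate
Conditions: Cu(OAc)2 (1 equiv), pyridine, 4 Å molecular sieves, CH2Cl2, air, rt
Reagents that add atoms: none
Why: Chan–Lam oxidative O-arylation of a phenol with an arylboronic acid runs at room temperature and should leave the aldehyde, the methyl ester and the benzyl ether untouched.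

Step 2
Reactants: 3 methyl 3-{4-[2-(benzyloxy)-5-formylphenoxy]phenyl}propanoate
Product: 4 methyl 3-{4-[2-(benzyloxy)-5-ethenylphenoxy]phenyl}propanoate
Conditions: Ph3PCH3Br, NaN(SiMe3)2, THF, 0 °C; then 3, −78 °C to rt
Reagents that add atoms: methyltriphenylphosphonium bromide, C[P+](c1ccccc1)(c1ccccc1)c1ccccc1.[Br-]
Why: Wittig methylenation, in which the aryl aldehyde should react with the non-stabilised ylide far faster than the methyl ester.

Step 3
Reactants: 4 methyl 3-{4-[2-(benzyloxy)-5-ethenylphenoxy]phenyl}propanoate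
Product: 5 3-{4-[2-(benzyloxy)-5-ethenylphenoxy]phenyl}propanal
Conditions: i-Bu2AlH (1.1 equiv), CH2Cl2, −78 °C; aq. potassium sodium tartrate
Reagents that add atoms: none
Why: partial ester reduction, in which the aluminium hemiacetal formed at −78 °C should collapse to the aldehyde only on work-up, with styrene and ethers inert.

Step 4
Reactants: 5 3-{4-[2-(benzyloxy)-5-ethenylphenoxy]phenyl}propanal
Product: 6 1-(benzyloxy)-2-[4-(4,4-dibromobut-3-en-1-yl)phenoxy]-4-ethenylbenzene
Conditions: CBr4, PPh3, CH2Cl2, 0 °C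
Reagents that add atoms: carbon tetrabromide, BrC(Br)(Br)Br
Why: first stage of the Corey–Fuchs sequence (dibromomethylenation by Ph3P=CBr2), a Wittig-type olefination that should tolerate the styrene and the ethers.

Step 5
Reactants: 6 1-(benzyloxy)-2-[4-(4,4-dibromobut-3-en-1-yl)phenoxy]-4-ethenylbenzene; 7 3-ethenylphenol
Product: 9 1-(benzyloxy)-4-ethenyl-2-{4-[4-(3-ethenylphenoxy)but-3-yn-1-yl]phenoxy}benzene, via bromo enol ether 8 (not isolated)
Conditions: CuI (10 mol%), 2,2'-bipyridine, K3PO4, toluene, 110 °C; then KOt-Bu, 1,4-dioxane, rt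
Reagents that add atoms: none
Why: copper-catalysed Ullmann-type vinylic C–O coupling of the phenol at the less hindered C–Br bond of the 1,1-dibromoalkene should give the (Z)-bromo enol ether, whose anti H and Br are then lost by E2 elimination to give the aryl ynol ether.

Step 6
Reactants: 10 3-bromocyclobutan-1-one
Product: 11 cyclobut-2-en-1-one
Conditions: n-Bu3N, neat, rt; vacuum transfer into a −78 °C trap, used as a cold solution
Reagents that add atoms: none
Why: amine-induced E1cB dehydrobromination of the β-bromo ketone, with the volatile enone removed from the base as it forms.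

Step 7
Reactants: 9 1-(benzyloxy)-4-ethenyl-2-{4-[4-(3-ethenylphenoxy)but-3-yn-1-yl]phenoxy}benzene; 11 cyclobut-2-en-1-one
Product: 16 2-(2-{4-[2-(benzyloxy)-5-ethenylphenoxy]phenyl}ethyl)-3-(3-ethenylphenoxy)phenol, via vinylketene 12 (not isolated), via vinylcyclobutenone 13 (not isolated), via dienylketene 14 (not isolated), via cyclohexadienone 15 (not isolated)
Conditions: 11 (2 equiv), BHT (cat.), toluene, 80 °C then 110 °C, sealed tube
Reagents that add atoms: none
Why: Danheiser benzannulation: cyclobutenone 11 opens reversibly (4π electrocyclic) to vinylketene 12, the oxygen-polarised ynol ether 9 attacks the ketene carbonyl carbon through its β-carbon (the one bearing the CH2CH2 arm), and the ketene α-carbon then bonds to the aryloxy-bearing alkyne carbon, closing cyclobutenone 13 by a regiospecific [2+2] cycloaddition. 4π opening of 13 gives dienylketene 14, which closes ring D by thermal 6π electrocyclisation to cyclohexadienone 15 and tautomerises to phenol 16. The closest known reaction type is the thermal benzannulation of cyclobutenones with alkynyl ethers and siloxyalkynes, which gives resorcinol monoethers of this regiochemistry. Modes of closure: the four-membered ring by ketene–alkyne [2+2] cycloaddition, the six-membered ring D by disrotatory 6π electrocyclisation; no stereocentre survives, because the sp3 carbon of 13 ends up aromatic. The step needs regioselectivity, secured by the polarisation of the ynol ether, and chemoselectivity for the alkyne over the two styrene groups, secured by the much higher ketenophilicity of an oxygen-substituted alkyne; since carbons 5 and 6 of ring D carry only hydrogen, even the opposite alkyne orientation would converge on quinone 17 after step 8.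

Step 8
Reactants: 16 2-(2-{4-[2-(benzyloxy)-5-ethenylphenoxy]phenyl}ethyl)-3-(3-ethenylphenoxy)phenol
Product: 17 2-(2-{4-[2-(benzyloxy)-5-ethenylphenoxy]phenyl}ethyl)-3-(3-ethenylphenoxy)cyclohexa-2,5-diene-1,4-dione
Conditions: Fremy's salt, K2[ON(SO3)2] (2.5 equiv), KH2PO4 buffer, acetone–H2O, rt
Reagents that add atoms: Fremy's salt (potassium nitrosodisulfonate), [K+].[K+].[O]N(S(=O)(=O)[O-])S(=O)(=O)[O-]
Why: Teuber oxidation, in which the phenoxyl radical of the only free phenol should be trapped at its unsubstituted para position by a second nitroxyl and collapse to the para-quinone.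

Step 9
Reactants: 17 2-(2-{4-[2-(benzyloxy)-5-ethenylphenoxy]phenyl}ethyl)-3-(3-ethenylphenoxy)cyclohexa-2,5-diene-1,4-dione
Product: 18 macrocyclic stilbene quinone (the ring B O-benzyl ether of the target with CH=CH in place of the CH2CH2 bridge between rings B and C)
Conditions: second-generation Hoveyda–Grubbs catalyst, RuCl2(H2IMes)(=CH-C6H4-2-O-i-Pr) (10 mol%), toluene (1 mM), 80 °C, argon sparge
Reagents that add atoms: none
Why: ring-closing metathesis of the two styrene termini should close the 18-membered ring under high dilution, driven by loss of ethylene, with a phosphine-free catalyst chosen so that no phosphine adds to the quinone.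

Step 10
Reactants: 18 macrocyclic stilbene quinone
Product: 20 marchantinquinone, via macrocyclic hydroquinone 19 (not isolated)
Conditions: H2 (1 atm), Pd/C, EtOAc–MeOH, rt; filter; then Ag2O, MgSO4, Et2O, rt
Reagents that add atoms: none
Why: heterogeneous hydrogenation should saturate the stilbene, hydrogenolyse the benzyl ether and reduce the quinone to the hydroquinone, which Ag2O should re-oxidise selectively, since the ring B monophenol is not oxidised by this reagent.

Compound list
1 | [4-(3-methoxy-3-oxopropyl)phenyl]boronic acid | COC(=O)CCc1ccc(cc1)B(O)O | starting material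
2 | 4-(benzyloxy)-3-hydroxybenzaldehyde | O=Cc1ccc(OCc2ccccc2)c(O)c1 | starting material
3 | methyl 3-{4-[2-(benzyloxy)-5-formylphenoxy]phenyl}propanoate | COC(=O)CCc1ccc(cc1)Oc1cc(C=O)ccc1OCc1ccccc1 | intermediate
4 | methyl 3-{4-[2-(benzyloxy)-5-ethenylphenoxy]phenyl}propanoate | COC(=O)CCc1ccc(cc1)Oc1cc(C=C)ccc1OCc1ccccc1 | intermediate
5 | 3-{4-[2-(benzyloxy)-5-ethenylphenoxy]phenyl}propanal | O=CCCc1ccc(cc1)Oc1cc(C=C)ccc1OCc1ccccc1 | intermediate
6 | 1-(benzyloxy)-2-[4-(4,4-dibromobut-3-en-1-yl)phenoxy]-4-ethenylbenzene | BrC(Br)=CCCc1ccc(cc1)Oc1cc(C=C)ccc1OCc1ccccc1 | intermediate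
7 | 3-ethenylphenol | Oc1cccc(C=C)c1 | starting material
8 | 1-(benzyloxy)-2-{4-[(3Z)-4-bromo-4-(3-ethenylphenoxy)but-3-en-1-yl]phenoxy}-4-ethenylbenzene (bromo enol ether) | Br/C(Oc1cccc(C=C)c1)=C\CCc1ccc(cc1)Oc1cc(C=C)ccc1OCc1ccccc1 | intermediate (not isolated)
9 | 1-(benzyloxy)-4-ethenyl-2-{4-[4-(3-ethenylphenoxy)but-3-yn-1-yl]phenoxy}benzene (aryl ynol ether) | C=Cc1cccc(c1)OC#CCCc1ccc(cc1)Oc1cc(C=C)ccc1OCc1ccccc1 | intermediate
10 | 3-bromocyclobutan-1-one | O=C1CC(Br)C1 | starting material
11 | cyclobut-2-en-1-one | O=C1C=CC1 | intermediate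
12 | buta-1,3-dien-1-one (vinylketene) | C=CC=C=O | intermediate (not isolated)
13 | racemic 2-(2-{4-[2-(benzyloxy)-5-ethenylphenoxy]phenyl}ethyl)-4-ethenyl-3-(3-ethenylphenoxy)cyclobut-2-en-1-one | O=C1C(CCc2ccc(cc2)Oc2cc(C=C)ccc2OCc2ccccc2)=C(Oc2cccc(C=C)c2)C1C=C | intermediate (not isolated)
14 | (3E)-2-(2-{4-[2-(benzyloxy)-5-ethenylphenoxy]phenyl}ethyl)-3-(3-ethenylphenoxy)hexa-1,3,5-trien-1-one (dienylketene, vinyl group cis to the ketene-bearing carbon) | O=C=C(CCc1ccc(cc1)Oc1cc(C=C)ccc1OCc1ccccc1)/C(Oc1cccc(C=C)c1)=C\C=C | intermediate (not isolated)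
15 | 2-(2-{4-[2-(benzyloxy)-5-ethenylphenoxy]phenyl}ethyl)-3-(3-ethenylphenoxy)cyclohexa-2,4-dien-1-one | O=C1CC=CC(Oc2cccc(C=C)c2)=C1CCc1ccc(cc1)Oc1cc(C=C)ccc1OCc1ccccc1 | intermediate (not isolated)
16 | 2-(2-{4-[2-(benzyloxy)-5-ethenylphenoxy]phenyl}ethyl)-3-(3-ethenylphenoxy)phenol | Oc1cccc(Oc2cccc(C=C)c2)c1CCc1ccc(cc1)Oc1cc(C=C)ccc1OCc1ccccc1 | intermediate
17 | 2-(2-{4-[2-(benzyloxy)-5-ethenylphenoxy]phenyl}ethyl)-3-(3-ethenylphenoxy)cyclohexa-2,5-diene-1,4-dione | O=C1C=CC(=O)C(Oc2cccc(C=C)c2)=C1CCc1ccc(cc1)Oc1cc(C=C)ccc1OCc1ccccc1 | intermediate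
18 | macrocyclic stilbene quinone (ring B O-benzyl ether of the target with a CH=CH bridge between rings B and C, E/Z mixture) | O=C1C=CC(=O)C2=C1CCc1ccc(cc1)Oc1cc(ccc1OCc1ccccc1)C=Cc1cccc(c1)O2 | intermediate
19 | macrocyclic hydroquinone (the target with ring D as a 1,4-dihydroxybenzene) | Oc1ccc(O)c2c1CCc1ccc(cc1)Oc1cc(ccc1O)CCc1cccc(c1)O2 | intermediate (not isolated)
20 | marchantinquinone | O=C1C=CC(=O)C2=C1CCc1ccc(cc1)Oc1cc(ccc1O)CCc1cccc(c1)O2 | target

Total step count: 10. Longest linear sequence: 9 steps (steps 1–5 and 7–10); step 6 is a one-step branch.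

Steps most likely to fail

1. Step 7 (benzannulation). The aryl ynol ether is a weaker ketenophile than alkyl or silyl ynol ethers, so trapping of the transient vinylketene may be slow. Ketene oligomerisation and O-acylation of the product phenol by excess ketene could then take over. The fallback sets out from ester 4 and returns to the route at phenol 16. Kowalski ynolate formation from 4 (CH2Br2, lithium 2,2,6,6-tetramethylpiperidide, THF, −78 °C; then n-BuLi, −78 °C to rt) followed by O-silylation with i-Pr3SiCl should give siloxyalkyne F1, a proven partner class for this benzannulation. Heating F1 with cyclobutenone 11 (toluene, 80 °C) should give silyloxyphenol F2. Chan–Lam arylation of the free hydroxyl of F2 with (3-ethenylphenyl)boronic acid (Cu(OAc)2, pyridine, CH2Cl2, air) should give silyl diaryl ether F3, and n-Bu4NF in THF should then release 16. Because the 2-alkylresorcinol core is symmetric, arylating one oxygen and freeing the other leads to the same phenol 16.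

2. Step 9 (ring-closing metathesis). Intermolecular metathesis of the styrene ends (oligomerisation, cyclic dimer formation) may outrun closure of the 18-membered ring, or the catalyst may stall. The fallback sets out from phenol 16 and returns at 18. Lemieux–Johnson cleavage of both vinyl groups of 16 (OsO4 cat., NaIO4, 2,6-lutidine, dioxane–H2O) should give dialdehyde F4. Intramolecular McMurry coupling (TiCl4, Zn, pyridine, THF, reflux, high dilution) should give macrocyclic stilbene phenol F5. Teuber oxidation of F5 with Fremy's salt, K2[ON(SO3)2], as in step 8 should then give 18.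

3. Step 5 (ynol ether formation). A second C–O coupling at the dibromoalkene (ketene acetal formation) or base-induced alkyne-to-allene isomerisation during the dehydrobromination may erode the ynol ether. The fallback sets out from ester 4 and returns at ynol ether 9. Chloromethylation of 4 with LiCH2Cl generated in the flask (ICH2Cl, MeLi·LiBr, THF, −78 °C) should give chloromethyl ketone F6. Williamson etherification with 3-ethenylphenol 7 (K2CO3, NaI cat., acetone) should give aryloxy ketone F7. Regioselective enolisation on the more acidic aryloxy-bearing side and O-triflation (LiN(SiMe3)2, PhNTf2, THF, −78 °C) should give enol triflate F8, which KOt-Bu should convert in the same flask by anti-elimination into 9.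

Further compounds
F1 | step 7 | triisopropyl[(4-{4-[2-(benzyloxy)-5-ethenylphenoxy]phenyl}but-1-yn-1-yl)oxy]silane | CC(C)[Si](C(C)C)(C(C)C)OC#CCCc1ccc(cc1)Oc1cc(C=C)ccc1OCc1ccccc1
F2 | step 7 | 2-(2-{4-[2-(benzyloxy)-5-ethenylphenoxy]phenyl}ethyl)-3-[(triisopropylsilyl)oxy]phenol | Oc1cccc(O[Si](C(C)C)(C(C)C)C(C)C)c1CCc1ccc(cc1)Oc1cc(C=C)ccc1OCc1ccccc1
F3 | step 7 | [2-(2-{4-[2-(benzyloxy)-5-ethenylphenoxy]phenyl}ethyl)-3-(3-ethenylphenoxy)phenoxy]triisopropylsilane | C=Cc1cccc(c1)Oc1cccc(O[Si](C(C)C)(C(C)C)C(C)C)c1CCc1ccc(cc1)Oc1cc(C=C)ccc1OCc1ccccc1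
F4 | step 9 | 4-(benzyloxy)-3-(4-{2-[2-(3-formylphenoxy)-6-hydroxyphenyl]ethyl}phenoxy)benzaldehyde | Oc1cccc(Oc2cccc(C=O)c2)c1CCc1ccc(cc1)Oc1cc(C=O)ccc1OCc1ccccc1
F5 | step 9 | macrocyclic stilbene phenol (18 with ring D as the 2-alkyl-3-aryloxyphenol in place of the quinone) | Oc1cccc2c1CCc1ccc(cc1)Oc1cc(ccc1OCc1ccccc1)C=Cc1cccc(c1)O2
F6 | step 5 | 4-{4-[2-(benzyloxy)-5-ethenylphenoxy]phenyl}-1-chlorobutan-2-one | ClCC(=O)CCc1ccc(cc1)Oc1cc(C=C)ccc1OCc1ccccc1
F7 | step 5 | 4-{4-[2-(benzyloxy)-5-ethenylphenoxy]phenyl}-1-(3-ethenylphenoxy)butan-2-one | C=Cc1cccc(c1)OCC(=O)CCc1ccc(cc1)Oc1cc(C=C)ccc1OCc1ccccc1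
F8 | step 5 | (1Z)-4-{4-[2-(benzyloxy)-5-ethenylphenoxy]phenyl}-1-(3-ethenylphenoxy)but-1-en-2-yl trifluoromethanesulfonate | C=Cc1cccc(c1)O/C=C(\OS(=O)(=O)C(F)(F)F)CCc1ccc(cc1)Oc1cc(C=C)ccc1OCc1ccccc1
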